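Two questions stand on this flask, and a dispute hangs on the first.

substrate 2.0 M; gas phase 120 mM (held); time 30 min

- amount of target and crystals together at 30 min, in percent of the substrate charged
- concentration of dissolved gas in solution at 30 min, in percent of saturation

- percent here means substrate units held: one side product counts as two
- what is said of target includes crystals
- crystals is a solid; its amount is given per volume of the solution
- at the start none of the gas is dissolved
- run time (flask): 30 min

    crystals ⇌ target, rate k1*(cs1 - [target]) while solid is left; crystals form when [target] > cs1 (cs1 = 25 mM, k1 = 0.39 /s)
    gas phase ⇌ dissolved gas, rate k2*(csat - [dissolved gas]) (k2 = 1.7 /s, csat = 120 mM)
    substrate + target → side product (k3 = 0.0041 /M/s)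
    substrate + dissolved gas ⇌ target (K4 = 16 /M, k4 = 0.032 /M/s)

Turn the constants into times. Gas enters solution in 0.588 s, crystals answer in 2.56 s, and dissolved gas at saturation takes substrate away with a time of 4.34 min. Because gas transfer is faster than that, dissolved gas stays near 120 mM and substrate falls pseudo-first-order. The asked time is 6.91 such times, so I put substrate at its balance with dissolved target, 0.651% of the charge, and the gas at >99.9% of saturation.

The dispute is over the loss. Each side product takes one substrate and one target, two units, so the share lost is twice the side rate over the forward rate. Substrate cancels, leaving dissolved target over dissolved gas. One chemist holds dissolved target at its solubility, 25 mM: the share is 5.34% and y is 94.0%. The other says crystals grow only on an excess, so dissolved target stands above solubility by the forward rate over the dissolution coefficient, 19.7 mM at the charge, shrinking with substrate. Averaged down to empty, that adds 2.10%. I side with the second. The side toll, the part of the charge turned into side product while substrate falls to its balance, solubility part plus lag part, is 7.44%, which gives y of 91.9%.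

The forecast gave 92% and 99.9%, reasoning that “Gas transfer far outruns the reaction”. The flask gives 92.0% and >99.9%, with side product at 7.30% and substrate at 0.721%.

In this flask at 2.75 min, substrate went into target (forward rate alone) 26 times as fast as into side product, less than the 37.5 that dissolved target at solubility gives. The solubility view has its region late in this flask: at 30.0 min the forward rate supports an excess of 0.142 mM, far less than solubility. For the neighbour charged with 1.2 M, the toll reckons to 6.60%. That flask gives side product 6.64% and target with crystals 92.2% at 30.0 min.

(The constants are made up; the result is computed.)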